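Ring C of the middle flavan (O1, C2, C3, C4, C4a, C8a) is not taken from epicatechin but built in one operation: an oxa-Povarov [4+2] annulation in which the aryl oxocarbenium C4a=C8a–O1+=C2, raised on a phloroglucinol ring A that already carries the upper epicatechin gallate at C6, adds across the C3=C4 bond of an (E)-enol gallate held on C8 of catechin. This forms C2–C3 and C4–C4a, closes ring C, sets three stereocentres and brings in the second gallate. It exploits the symmetric 1,3,5-trioxygenated ring A: both carbons ortho to O1 are equivalent, so either closure gives the 4→6-linked product. The precursor is an O-aryl N,O-acetal of 3,4-bis(benzyloxy)benzaldehyde.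

Key step: step 12

Remark: the three flavan units are called upper, middle and lower, each with flavan numbering (O1, C2, C3, C4, C4a, C5 to C8, C8a), and commercial (−)-epicatechin and (+)-catechin supply the upper and lower units.

Step 1
Reactants: 1 (−)-epicatechin
Product: 2 5,7,3',4'-tetra-O-benzyl-(−)-epicatechin
Conditions: BnBr (4.4 equiv), K2CO3, DMF, 0 °C to rt
Reagents that add atoms: benzyl bromide (BrCc1ccccc1)
Why: Williamson ether synthesis: K2CO3 deprotonates only the four phenols, so the secondary 3-OH stays free and no stereocentre is touched.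

Step 2
Reactants: 2 5,7,3',4'-tetra-O-benzyl-(−)-epicatechin
Product: 3 4β-(2-ethoxyethoxy)-5,7,3',4'-tetra-O-benzylepicatechin
Conditions: DDQ (2 equiv), 2-ethoxyethanol (5 equiv), CH2Cl2, rt
Reagents that add atoms: 2-ethoxyethanol (CCOCCO)
Why: DDQ benzylic oxidation: hydride abstraction at C4 gives the ring A-stabilised flavan-4-yl cation, which the alcohol traps trans to the 3-OH (4β), the standard C4 activation of benzylated flavan-3-ols.

Step 3
Reactants: 3 4β-(2-ethoxyethoxy)-5,7,3',4'-tetra-O-benzylepicatechin; 4 3,4,5-tris(benzyloxy)benzoic acid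
Product: 5 4β-(2-ethoxyethoxy)-5,7,3',4'-tetra-O-benzylepicatechin 3-O-[3,4,5-tris(benzyloxy)benzoate]
Conditions: DCC, DMAP (cat.), CH2Cl2, rt
Reagents that add atoms: none
Why: Steglich esterification acylates the axial 3-OH with retention at C3 and installs the upper gallate before any acid-labile interflavan bond exists.

Step 4
Reactants: 5 4β-(2-ethoxyethoxy)-5,7,3',4'-tetra-O-benzylepicatechin 3-O-[3,4,5-tris(benzyloxy)benzoate]; 6 3,5-bis(benzyloxy)phenol
Product: 7 4β-[2,6-bis(benzyloxy)-4-hydroxyphenyl]-5,7,3',4'-tetra-O-benzylepicatechin 3-O-[3,4,5-tris(benzyloxy)benzoate]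
Conditions: 6 (4 equiv), BF3·OEt2 (0.3 equiv), CH2Cl2–Et2O, −78 to −30 °C
Reagents that add atoms: none
Why: Friedel–Crafts alkylation: the Lewis acid ionises the C4 ether and the phenol attacks through the carbon para to its OH (the strongest para donor, between the two benzyloxy groups), anti to the C3 gallate, which sets 4β (3,4-trans).

Step 5
Reactants: 8 3,4-bis(benzyloxy)benzaldehyde
Product: 9 1-{chloro[3,4-bis(benzyloxy)phenyl]methyl}-1H-benzotriazole (racemic)
Conditions: 1H-benzotriazole, SOCl2, CH2Cl2, 0 °C to rt, used crude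
Reagents that add atoms: 1H-benzotriazole (c1ccc2[nH]nnc2c1); thionyl chloride (O=S(Cl)Cl)
Why: Benzotriazole-mediated α-chloroalkylation (condensation of aldehyde, benzotriazole and thionyl chloride) gives the 1-(α-chloroalkyl)benzotriazole, whose new centre is racemic and is erased in step 12.

Step 6
Reactants: 7 4β-[2,6-bis(benzyloxy)-4-hydroxyphenyl]-5,7,3',4'-tetra-O-benzylepicatechin 3-O-[3,4,5-tris(benzyloxy)benzoate]; 9 1-{chloro[3,4-bis(benzyloxy)phenyl]methyl}-1H-benzotriazole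
Product: 10 O-aryl N,O-acetal: 7 whose phenol oxygen carries the (1H-benzotriazol-1-yl)[3,4-bis(benzyloxy)phenyl]methyl group (both epimers at the acetal carbon)
Conditions: NaH, THF–DMF, 0 °C to rt
Reagents that add atoms: none
Why: O-Alkylation of the sodium phenoxide by the α-chloroalkylbenzotriazole (SN1-like substitution through the benzotriazole-stabilised cation) gives a base-stable 1-(α-aryloxyalkyl)benzotriazole, a latent aryl oxocarbenium ion; the acetal carbon is a mixture of epimers that converge later.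

Step 7
Reactants: 11 (+)-catechin
Product: 12 5,7,3',4'-tetra-O-benzyl-(+)-catechin
Conditions: BnBr (4.4 equiv), K2CO3, DMF, 0 °C to rt
Reagents that add atoms: benzyl bromide (BrCc1ccccc1)
Why: Williamson ether synthesis on the four phenols only, as in step 1; no stereocentre is touched.

Step 8
Reactants: 12 5,7,3',4'-tetra-O-benzyl-(+)-catechin
Product: 13 3,5,7,3',4'-penta-O-benzyl-(+)-catechin
Conditions: NaH, BnBr, Bu4NI (cat.), DMF, 0 °C to rt
Reagents that add atoms: benzyl bromide (BrCc1ccccc1)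
Why: Williamson ether synthesis on the secondary alkoxide protects the only hydroxyl that must stay free in the target as a benzyl ether, removable in the last step; C3 is not touched.

Step 9
Reactants: 13 3,5,7,3',4'-penta-O-benzyl-(+)-catechin
Product: 14 8-bromo-3,5,7,3',4'-penta-O-benzyl-(+)-catechin
Conditions: NBS (1.05 equiv), CH2Cl2, −78 to 0 °C, dark
Reagents that add atoms: N-bromosuccinimide (O=C1CCC(=O)N1Br)
Why: Electrophilic aromatic bromination of the phloroglucinol-type ring A goes to C8, the position known to react in 5,7-di-O-benzylflavans, and marks the carbon that becomes the 4→8 junction.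

Step 10
Reactants: 14 8-bromo-3,5,7,3',4'-penta-O-benzyl-(+)-catechin; 15 (E)-1,2-bis(4,4,5,5-tetramethyl-1,3,2-dioxaborolan-2-yl)ethene
Product: 17 potassium (E)-2-(3,5,7,3',4'-penta-O-benzylcatechin-8-yl)vinyltrifluoroborate, via alkenyl pinacol boronate 16 (not isolated)
Conditions: 15 (3 equiv), Pd(OAc)2 (5 mol %), SPhos (10 mol %), K3PO4, 1,4-dioxane–H2O, 80 °C; then KHF2, MeOH–H2O, rt; 17 extracted into acetone–CH2Cl2
Reagents that add atoms: potassium hydrogen difluoride (F.[F-].[K+])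
Why: Suzuki–Miyaura mono-coupling with an excess of the bis-boronate transfers the (E)-2-borylvinyl group with retention of alkene geometry, and KHF2 then turns the pinacol boronate into the trifluoroborate, which extraction frees from the water-soluble bis(trifluoroborate) of surplus 15.

Step 11
Reactants: 17 potassium (E)-2-(3,5,7,3',4'-penta-O-benzylcatechin-8-yl)vinyltrifluoroborate; 4 3,4,5-tris(benzyloxy)benzoic acid
Product: 18 (E)-2-(3,5,7,3',4'-penta-O-benzylcatechin-8-yl)vinyl 3,4,5-tris(benzyloxy)benzoate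
Conditions: CuBr (10 mol %), DMAP (0.2 equiv), 4 Å MS, O2 (1 atm), CH2Cl2, 40 °C
Reagents that add atoms: none
Why: Chan–Lam-type copper-catalysed oxidative C–O coupling of an alkenyltrifluoroborate with a carboxylic acid proceeds with retention at the alkenyl carbon and gives the (E)-enol ester directly with the gallate in place.

Step 12
Reactants: 10 O-aryl N,O-acetal; 18 (E)-2-(3,5,7,3',4'-penta-O-benzylcatechin-8-yl)vinyl 3,4,5-tris(benzyloxy)benzoate
Product: 21 nonadeca-O-benzyl derivative of the target, via aryl oxocarbenium ion 19 (not isolated), via C4 benzylic cation 20 (not isolated)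
Conditions: 3,3'-bis(2,4,6-triisopropylphenyl)-1,1'-binaphthyl-2,2'-diyl N-(trifluoromethanesulfonyl)phosphoramide (20 mol %, using the enantiomer that gives the (2R,3R) middle unit), 5 Å MS, toluene–CH2Cl2, −60 to −30 °C, slow addition of 10 to 18 (1.5 equiv)
Reagents that add atoms: none
Why: Proposed new method: the chiral acid protonates the benzotriazole of 10, which leaves to give the (E)-aryl oxocarbenium ion 19 as a contact ion pair; C3 of 18 (the alkene carbon that bears the acyloxy group) attacks C2 of 19 because the 2,4,6-trioxygenated ring A of the catechin makes C4 the cation-stabilising end, and the resulting cation 20 (a p-quinone-methide-type cation that the gallate carbonyl can bridge) is captured by C4a of the middle ring A, the proton going back to the catalyst anion. The closest known reaction type is the Lewis acid-promoted oxa-Povarov reaction of aryl oxocarbenium ions with styrenes (Prins addition followed by Friedel–Crafts closure), extended here to a β-acyloxystyrene and to a chiral counteranion of the kind used in Brønsted acid-catalysed aza-Povarov reactions. One ring closes, the middle pyran, by a 6-endo-trig cationic π-cyclisation onto the C4a=C8a bond, which completes a formal [4+2] cycloaddition of the 2-oxadiene C4a=C8a–O1+=C2 with C3=C4. C3 and C4 come out trans because both new bonds are made on the same face of the (E)-alkene (directly or by double inversion through the trans-1,3-dioxolan-2-ylium form of 20), and C2 and C4 come out trans because the C2 aryl group of the (E)-oxocarbenium ends equatorial while the C4 aryl group goes pseudoaxial to escape the peri C5 benzyloxy group, which together fix 2,3-cis. The absolute sense (2R,3R at the new C2 and C3) is not secured by the remote stereocentres of the substrate and is assigned to the chiral phosphoramide anion, and because the upper and lower units are chiral the wrong-face product would be a separable diastereomer. The step further needs regioselectivity at ring A, secured by the two identical benzyloxy groups at C5 and C7 that make both carbons ortho to O1 equivalent, and chemoselectivity against Friedel–Crafts attack of 19 on free arene positions, secured as far as possible by slow addition of 10 to an excess of 18.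

Step 13
Reactants: 21 nonadeca-O-benzyl derivative of the target
Product: 22 CNP0112921.1
Conditions: H2 (1 atm), Pd(OH)2/C, THF–MeOH–H2O, rt
Reagents that add atoms: none
Why: Catalytic hydrogenolysis cleaves all nineteen benzyl ethers under neutral conditions that leave the two gallate esters, the C2–O1 benzylic ether bonds and both interflavan bonds untouched; no stereocentre is affected.

Compound list

1 | (−)-epicatechin, (2R,3R)-2-(3,4-dihydroxyphenyl)chroman-3,5,7-triol | O[C@@H]1Cc2c(O)cc(O)cc2O[C@@H]1c1ccc(O)c(O)c1 | starting material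
2 | 5,7,3',4'-tetra-O-benzyl-(−)-epicatechin | O[C@@H]1Cc2c(OCc9ccccc9)cc(OCc9ccccc9)cc2O[C@@H]1c1ccc(OCc9ccccc9)c(OCc9ccccc9)c1 | intermediate
3 | 4β-(2-ethoxyethoxy)-5,7,3',4'-tetra-O-benzylepicatechin (2,3-cis, 3,4-trans) | O[C@@H]1[C@@H](OCCOCC)c2c(OCc9ccccc9)cc(OCc9ccccc9)cc2O[C@@H]1c1ccc(OCc9ccccc9)c(OCc9ccccc9)c1 | intermediate
4 | 3,4,5-tris(benzyloxy)benzoic acid | OC(=O)c1cc(OCc2ccccc2)c(OCc2ccccc2)c(OCc2ccccc2)c1 | starting material
5 | 4β-(2-ethoxyethoxy)-5,7,3',4'-tetra-O-benzylepicatechin 3-O-[3,4,5-tris(benzyloxy)benzoate] | O=C(O[C@@H]1[C@@H](OCCOCC)c2c(OCc9ccccc9)cc(OCc9ccccc9)cc2O[C@@H]1c1ccc(OCc9ccccc9)c(OCc9ccccc9)c1)c1cc(OCc9ccccc9)c(OCc9ccccc9)c(OCc9ccccc9)c1 | intermediate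
6 | 3,5-bis(benzyloxy)phenol | Oc1cc(OCc2ccccc2)cc(OCc2ccccc2)c1 | starting material
7 | 4β-[2,6-bis(benzyloxy)-4-hydroxyphenyl]-5,7,3',4'-tetra-O-benzylepicatechin 3-O-[3,4,5-tris(benzyloxy)benzoate] (2,3-cis, 3,4-trans) | O=C(O[C@@H]1[C@@H](c2c(OCc9ccccc9)cc(O)cc2OCc9ccccc9)c2c(OCc9ccccc9)cc(OCc9ccccc9)cc2O[C@@H]1c1ccc(OCc9ccccc9)c(OCc9ccccc9)c1)c1cc(OCc9ccccc9)c(OCc9ccccc9)c(OCc9ccccc9)c1 | intermediate
8 | 3,4-bis(benzyloxy)benzaldehyde | O=Cc1ccc(OCc2ccccc2)c(OCc2ccccc2)c1 | starting material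
9 | 1-{chloro[3,4-bis(benzyloxy)phenyl]methyl}-1H-benzotriazole (racemic) | ClC(c1ccc(OCc2ccccc2)c(OCc2ccccc2)c1)n1nnc2ccccc12 | intermediate
10 | O-aryl N,O-acetal: 7 with its phenol oxygen bonded to the (1H-benzotriazol-1-yl)[3,4-bis(benzyloxy)phenyl]methyl carbon (both epimers at that carbon) | O=C(O[C@@H]1[C@@H](c2c(OCc9ccccc9)cc(OC(c3ccc(OCc9ccccc9)c(OCc9ccccc9)c3)n3nnc4ccccc34)cc2OCc9ccccc9)c2c(OCc9ccccc9)cc(OCc9ccccc9)cc2O[C@@H]1c1ccc(OCc9ccccc9)c(OCc9ccccc9)c1)c1cc(OCc9ccccc9)c(OCc9ccccc9)c(OCc9ccccc9)c1 | intermediate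
11 | (+)-catechin, (2R,3S)-2-(3,4-dihydroxyphenyl)chroman-3,5,7-triol | O[C@H]1Cc2c(O)cc(O)cc2O[C@@H]1c1ccc(O)c(O)c1 | starting material
12 | 5,7,3',4'-tetra-O-benzyl-(+)-catechin | O[C@H]1Cc2c(OCc9ccccc9)cc(OCc9ccccc9)cc2O[C@@H]1c1ccc(OCc9ccccc9)c(OCc9ccccc9)c1 | intermediate
13 | 3,5,7,3',4'-penta-O-benzyl-(+)-catechin | O(Cc9ccccc9)[C@H]1Cc2c(OCc9ccccc9)cc(OCc9ccccc9)cc2O[C@@H]1c1ccc(OCc9ccccc9)c(OCc9ccccc9)c1 | intermediate
14 | 8-bromo-3,5,7,3',4'-penta-O-benzyl-(+)-catechin | O(Cc9ccccc9)[C@H]1Cc2c(OCc9ccccc9)cc(OCc9ccccc9)c(Br)c2O[C@@H]1c1ccc(OCc9ccccc9)c(OCc9ccccc9)c1 | intermediate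
15 | (E)-1,2-bis(4,4,5,5-tetramethyl-1,3,2-dioxaborolan-2-yl)ethene | CC1(C)OB(/C=C/B2OC(C)(C)C(C)(C)O2)OC1(C)C | starting material
16 | 8-[(E)-2-(4,4,5,5-tetramethyl-1,3,2-dioxaborolan-2-yl)vinyl]-3,5,7,3',4'-penta-O-benzylcatechin (not isolated) | O(Cc9ccccc9)[C@H]1Cc2c(OCc9ccccc9)cc(OCc9ccccc9)c(/C=C/B3OC(C)(C)C(C)(C)O3)c2O[C@@H]1c1ccc(OCc9ccccc9)c(OCc9ccccc9)c1 | intermediate
17 | potassium (E)-2-(3,5,7,3',4'-penta-O-benzylcatechin-8-yl)vinyltrifluoroborate | O(Cc9ccccc9)[C@H]1Cc2c(OCc9ccccc9)cc(OCc9ccccc9)c(/C=C/[B-](F)(F)F)c2O[C@@H]1c1ccc(OCc9ccccc9)c(OCc9ccccc9)c1.[K+] | intermediate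
18 | (E)-2-(3,5,7,3',4'-penta-O-benzylcatechin-8-yl)vinyl 3,4,5-tris(benzyloxy)benzoate | O(Cc9ccccc9)[C@H]1Cc2c(OCc9ccccc9)cc(OCc9ccccc9)c(/C=C/OC(=O)c3cc(OCc9ccccc9)c(OCc9ccccc9)c(OCc9ccccc9)c3)c2O[C@@H]1c1ccc(OCc9ccccc9)c(OCc9ccccc9)c1 | intermediate
19 | (E)-aryl oxocarbenium ion from 10 after loss of benzotriazole (cation of the ion pair with the catalyst anion; not isolated) | O=C(O[C@@H]1[C@@H](c2c(OCc9ccccc9)cc(/[O+]=C/c3ccc(OCc9ccccc9)c(OCc9ccccc9)c3)cc2OCc9ccccc9)c2c(OCc9ccccc9)cc(OCc9ccccc9)cc2O[C@@H]1c1ccc(OCc9ccccc9)c(OCc9ccccc9)c1)c1cc(OCc9ccccc9)c(OCc9ccccc9)c(OCc9ccccc9)c1 | intermediate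
20 | C4 benzylic cation after C2–C3 bond formation (2R,3R; drawn open, in equilibrium with its gallate-bridged 1,3-dioxolan-2-ylium form; not isolated) | O=C(O[C@@H]1[C@@H](c2c(OCc9ccccc9)cc(O[C@H](c3ccc(OCc9ccccc9)c(OCc9ccccc9)c3)[C@H](OC(=O)c3cc(OCc9ccccc9)c(OCc9ccccc9)c(OCc9ccccc9)c3)[CH+]c3c(OCc9ccccc9)cc(OCc9ccccc9)c4c3O[C@H](c3ccc(OCc9ccccc9)c(OCc9ccccc9)c3)[C@@H](OCc9ccccc9)C4)cc2OCc9ccccc9)c2c(OCc9ccccc9)cc(OCc9ccccc9)cc2O[C@@H]1c1ccc(OCc9ccccc9)c(OCc9ccccc9)c1)c1cc(OCc9ccccc9)c(OCc9ccccc9)c(OCc9ccccc9)c1 | intermediate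
21 | nonadeca-O-benzyl derivative of the target (all phenols and the lower 3-OH as benzyl ethers) | O=C(O[C@@H]1[C@@H](c2c(OCc9ccccc9)cc3c(c2OCc9ccccc9)[C@H](c2c(OCc9ccccc9)cc(OCc9ccccc9)c4c2O[C@H](c2ccc(OCc9ccccc9)c(OCc9ccccc9)c2)[C@@H](OCc9ccccc9)C4)[C@@H](OC(=O)c2cc(OCc9ccccc9)c(OCc9ccccc9)c(OCc9ccccc9)c2)[C@@H](c2ccc(OCc9ccccc9)c(OCc9ccccc9)c2)O3)c2c(OCc9ccccc9)cc(OCc9ccccc9)cc2O[C@@H]1c1ccc(OCc9ccccc9)c(OCc9ccccc9)c1)c1cc(OCc9ccccc9)c(OCc9ccccc9)c(OCc9ccccc9)c1 | intermediate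
22 | CNP0112921.1 | O=C(O[C@@H]1[C@@H](c2c(O)cc3c(c2O)[C@H](c2c(O)cc(O)c4c2O[C@H](c2ccc(O)c(O)c2)[C@@H](O)C4)[C@@H](OC(=O)c2cc(O)c(O)c(O)c2)[C@@H](c2ccc(O)c(O)c2)O3)c2c(O)cc(O)cc2O[C@@H]1c1ccc(O)c(O)c1)c1cc(O)c(O)c(O)c1 | target

Total step count: 13
Longest linear sequence: 7 steps (1 → 2 → 3 → 5 → 7 → 10 → 21 → 22, equal in length to 11 → 12 → 13 → 14 → 17 → 18 → 21 → 22)

Steps most likely to fail

Step 12 (proposed new method). The ion pair may show poor facial selectivity, since both partners are large and the resident stereocentres are remote. The released benzotriazole may buffer the acid and stop turnover. The oxocarbenium ion may be diverted into Friedel–Crafts attack on free arene carbons, and the C4 cation may lose a proton instead of closing. The fallback uses known chemistry and takes ring C of the middle unit from epicatechin instead of building it. It sets out from 2: NBS bromination should give 8-bromo-5,7,3',4'-tetra-O-benzyl-(−)-epicatechin F1, and Steglich esterification with 4 its 3-O-gallate F2. TMSOTf-mediated Friedel–Crafts coupling of 5 with F2 (only C6 is free) should give the 4β→6 dimer F3. DDQ oxidation of F3 with 2-ethoxyethanol at its only benzylic CH2 should give the C4 ether F4. TMSOTf coupling of F4 with 13 (attack at C8) should give the 8-bromo trimer F5. Hydrogenolysis of F5 (H2, Pd(OH)2/C, Et3N) removes the benzyl groups and the bromine and comes back to the route at 22.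

Step 4. The phenol may be alkylated at the carbon ortho to its OH instead of para, or twice, so that the wrong oxygen would later become O1. The fallback sets out from 5 and uses phloroglucinol, whose three ring carbons are equivalent. BF3·OEt2-mediated coupling should give the 4β-(2,4,6-trihydroxyphenyl) adduct F6. Triisopropylsilyl chloride with imidazole should silylate the unhindered para hydroxyl to give the mono-silyl ether F7. BnBr with K2CO3 should benzylate the two flanking hydroxyls to give the dibenzylated silyl ether F8. Tetrabutylammonium fluoride with acetic acid removes the silyl group and comes back at 7.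

Step 11. The electron-rich alkenylboron species may undergo protodeboronation or oxidative homocoupling before the C–O bond forms. The fallback sets out from 17: oxidation of the C–B bond (NaBO3·4H2O, THF–H2O) should give the arylacetaldehyde F9. Its enol is O-acylated (Et3N, DMAP) with 3,4,5-tris(benzyloxy)benzoyl chloride F10, made from 4 and oxalyl chloride. The resulting enol gallate contains the (Z)-isomer F11, and iodine-catalysed equilibration to the more stable (E)-isomer comes back at 18.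

Further compounds

F1 | step 12 | 8-bromo-5,7,3',4'-tetra-O-benzyl-(−)-epicatechin | O[C@@H]1Cc2c(OCc9ccccc9)cc(OCc9ccccc9)c(Br)c2O[C@@H]1c1ccc(OCc9ccccc9)c(OCc9ccccc9)c1
F2 | step 12 | 8-bromo-5,7,3',4'-tetra-O-benzylepicatechin 3-O-[3,4,5-tris(benzyloxy)benzoate] | O=C(O[C@@H]1Cc2c(OCc9ccccc9)cc(OCc9ccccc9)c(Br)c2O[C@@H]1c1ccc(OCc9ccccc9)c(OCc9ccccc9)c1)c1cc(OCc9ccccc9)c(OCc9ccccc9)c(OCc9ccccc9)c1
F3 | step 12 | perbenzylated epicatechin-3-O-gallate-(4β→6)-(8-bromoepicatechin-3-O-gallate) | O=C(O[C@@H]1[C@@H](c2c(OCc9ccccc9)c(Br)c3c(c2OCc9ccccc9)C[C@@H](OC(=O)c2cc(OCc9ccccc9)c(OCc9ccccc9)c(OCc9ccccc9)c2)[C@@H](c2ccc(OCc9ccccc9)c(OCc9ccccc9)c2)O3)c2c(OCc9ccccc9)cc(OCc9ccccc9)cc2O[C@@H]1c1ccc(OCc9ccccc9)c(OCc9ccccc9)c1)c1cc(OCc9ccccc9)c(OCc9ccccc9)c(OCc9ccccc9)c1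
F4 | step 12 | F3 with a 4β-(2-ethoxyethoxy) group on C4 of the brominated unit | O=C(O[C@@H]1[C@@H](c2c(OCc9ccccc9)c(Br)c3c(c2OCc9ccccc9)[C@H](OCCOCC)[C@@H](OC(=O)c2cc(OCc9ccccc9)c(OCc9ccccc9)c(OCc9ccccc9)c2)[C@@H](c2ccc(OCc9ccccc9)c(OCc9ccccc9)c2)O3)c2c(OCc9ccccc9)cc(OCc9ccccc9)cc2O[C@@H]1c1ccc(OCc9ccccc9)c(OCc9ccccc9)c1)c1cc(OCc9ccccc9)c(OCc9ccccc9)c(OCc9ccccc9)c1
F5 | step 12 | 21 with bromine on C8 of the middle unit | O=C(O[C@@H]1[C@@H](c2c(OCc9ccccc9)c(Br)c3c(c2OCc9ccccc9)[C@H](c2c(OCc9ccccc9)cc(OCc9ccccc9)c4c2O[C@H](c2ccc(OCc9ccccc9)c(OCc9ccccc9)c2)[C@@H](OCc9ccccc9)C4)[C@@H](OC(=O)c2cc(OCc9ccccc9)c(OCc9ccccc9)c(OCc9ccccc9)c2)[C@@H](c2ccc(OCc9ccccc9)c(OCc9ccccc9)c2)O3)c2c(OCc9ccccc9)cc(OCc9ccccc9)cc2O[C@@H]1c1ccc(OCc9ccccc9)c(OCc9ccccc9)c1)c1cc(OCc9ccccc9)c(OCc9ccccc9)c(OCc9ccccc9)c1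
F6 | step 4 | 4β-(2,4,6-trihydroxyphenyl)-5,7,3',4'-tetra-O-benzylepicatechin 3-O-[3,4,5-tris(benzyloxy)benzoate] | O=C(O[C@@H]1[C@@H](c2c(O)cc(O)cc2O)c2c(OCc9ccccc9)cc(OCc9ccccc9)cc2O[C@@H]1c1ccc(OCc9ccccc9)c(OCc9ccccc9)c1)c1cc(OCc9ccccc9)c(OCc9ccccc9)c(OCc9ccccc9)c1
F7 | step 4 | F6 with the para hydroxyl as its triisopropylsilyl ether | O=C(O[C@@H]1[C@@H](c2c(O)cc(O[Si](C(C)C)(C(C)C)C(C)C)cc2O)c2c(OCc9ccccc9)cc(OCc9ccccc9)cc2O[C@@H]1c1ccc(OCc9ccccc9)c(OCc9ccccc9)c1)c1cc(OCc9ccccc9)c(OCc9ccccc9)c(OCc9ccccc9)c1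
F8 | step 4 | triisopropylsilyl ether of 7 | O=C(O[C@@H]1[C@@H](c2c(OCc9ccccc9)cc(O[Si](C(C)C)(C(C)C)C(C)C)cc2OCc9ccccc9)c2c(OCc9ccccc9)cc(OCc9ccccc9)cc2O[C@@H]1c1ccc(OCc9ccccc9)c(OCc9ccccc9)c1)c1cc(OCc9ccccc9)c(OCc9ccccc9)c(OCc9ccccc9)c1
F9 | step 11 | 2-(3,5,7,3',4'-penta-O-benzylcatechin-8-yl)acetaldehyde | O(Cc9ccccc9)[C@H]1Cc2c(OCc9ccccc9)cc(OCc9ccccc9)c(CC=O)c2O[C@@H]1c1ccc(OCc9ccccc9)c(OCc9ccccc9)c1
F10 | step 11 | 3,4,5-tris(benzyloxy)benzoyl chloride | O=C(Cl)c1cc(OCc2ccccc2)c(OCc2ccccc2)c(OCc2ccccc2)c1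
F11 | step 11 | (Z)-2-(3,5,7,3',4'-penta-O-benzylcatechin-8-yl)vinyl 3,4,5-tris(benzyloxy)benzoate | O(Cc9ccccc9)[C@H]1Cc2c(OCc9ccccc9)cc(OCc9ccccc9)c(/C=C\OC(=O)c3cc(OCc9ccccc9)c(OCc9ccccc9)c(OCc9ccccc9)c3)c2O[C@@H]1c1ccc(OCc9ccccc9)c(OCc9ccccc9)c1
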